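**Plan**
- Retrosynthesis: the C6 methacrylate, C2 acetate and silyl groups are removed first; the butenolide is cut at C7=C11 and O–C12 (aldol condensation and enol-lactonisation of a C8 ketone with a silyl-protected hydroxypyruvate); the ten-membered ring is cut at C5–C6 with C3–C8 reconnected (retro anionic oxy-Cope).
- Enabling feature: C8 is a ketone-level carbon 1,5 to the Z C3=C4 alkene, so ring C1–C10 is the [3,3] isomer of a cyclohexanol built from C8, C9, C10, C1, C2, C3. It carries a Z-2-alkoxyvinyl arm (C7=C6) on carbinol C8 and an isopropenyl arm (C4=C5) on C3; its C10 and C2 oxygens are O1 and O3 of (−)-quinic acid.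
- Forward order: quinic acid ring (CO2H to CH3, 4,5-epoxide, isopropenyl at quinic C4, C5 ketone, alkoxyacetylide, Lindlar), then six-to-ten ring expansion, then the butenolide ring closed by lactonisation, then the two acylations.
- Stereochemistry: C10 and C2 are quinic C1 and C3. A temporary O1/O3 silylene bridge locks the chair so that the cuprate opens the epoxide at C4 with inversion and the acetylide adds cis to isopropenyl. C6 and the Z C3=C4 geometry come from the chair transition state of the oxy-Cope; the C8=C9 geometry is set by the ring.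

Key step: step 14

Remark: the macrocycle is numbered as a germacrane (ring C1–C10, lactone carbons C11–C13) and the cyclohexanes as quinic acid (quinic C1/C3/C4/C5 become germacrane C10/C2/C3/C8); the target is taken as 2R,6R,10S with 3Z and 8E, as its SMILES states.

Step 1
Reactants: 1 (−)-quinic acid
Product: 2 3,4-O-isopropylidenequinic acid 1,5-lactone
Conditions: 2,2-dimethoxypropane, TsOH·H2O (cat.), acetone, reflux
Reagents that add atoms: 2,2-dimethoxypropane COC(C)(C)OC
Why: Acid-catalysed acetonide formation on the cis-3,4-diol together with lactonisation of the carboxyl onto O5 (acetalisation/lactonisation) should leave only the tertiary hydroxyl free and change no stereocentre.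

Step 2
Reactants: 2 3,4-O-isopropylidenequinic acid 1,5-lactone
Product: 3 1-(hydroxymethyl)-3,4-O-isopropylidenecyclohexane-1,3,4,5-tetrol
Conditions: NaBH4, EtOH, 0 °C → rt
Reagents that add atoms: none
Why: Hydride reduction of the strained α-hydroxy lactone with NaBH4 should open it to the primary and secondary alcohols without touching the acetonide.

Step 3
Reactants: 3 1-(hydroxymethyl)-3,4-O-isopropylidenecyclohexane-1,3,4,5-tetrol
Product: 4 bis-mesylate (primary CH2OMs and 5-OMs; tertiary 1-OH free)
Conditions: MsCl (2.3 equiv), pyridine, CH2Cl2, 0 °C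
Reagents that add atoms: methanesulfonyl chloride CS(=O)(=O)Cl
Why: Mesylation (sulfonate ester formation) should take the primary and the secondary hydroxyl and spare the hindered tertiary one; the C5 mesylate blocks O5 in step 4 and is the leaving group of step 5.

Step 4
Reactants: 4 bis-mesylate
Product: 6 1-methyl-3,4-O-isopropylidene-5-O-mesylcyclohexane-1,3,4,5-tetrol, via spiro-epoxide 5 (not isolated)
Conditions: LiEt3BH (3 equiv), THF, −10 → 0 °C
Reagents that add atoms: none
Why: Super-Hydride reduction: the tertiary alkoxide should displace the neighbouring primary mesylate to spiro-epoxide 5, which hydride opens at its CH2 end (epoxide hydrogenolysis), so the former carboxyl carbon becomes the C1 methyl with C1 untouched, whereas SN2 attack on the β-oxygenated secondary mesylate is far slower.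

Step 5
Reactants: 6 1-methyl-3,4-O-isopropylidene-5-O-mesylcyclohexane-1,3,4,5-tetrol
Product: 8 4,5-epoxy-1-methylcyclohexane-1,3-diol (oxirane cis to both hydroxyls), via triol mesylate 7 (not isolated)
Conditions: 80% aq. AcOH, 45 °C; then K2CO3, MeOH, 0 °C → rt
Reagents that add atoms: none
Why: Acetal hydrolysis and then base-induced intramolecular SN2 (epoxide formation from a trans-β-hydroxy sulfonate): only O4 is anti to the C5 leaving group, so the oxirane should form with inversion at C5 on the face that carries O1 and O3.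

Step 6
Reactants: 8 4,5-epoxy-1-methylcyclohexane-1,3-diol
Product: 9 1,3-O-(di-tert-butylsilylene)-4,5-epoxy-1-methylcyclohexane-1,3-diol
Conditions: tBu2Si(OTf)2, 2,6-lutidine, CH2Cl2, −20 → 0 °C
Reagents that add atoms: di-tert-butylsilyl bis(trifluoromethanesulfonate) CC(C)(C)[Si](OS(=O)(=O)C(F)(F)F)(OS(=O)(=O)C(F)(F)F)C(C)(C)C
Why: Silylene acetal formation on a cis-1,3-diol (di-tert-butylsilylene protection); the six-membered O–Si–O bridge can exist only with O1 and O3 both axial, which locks the ring conformation for the next four steps.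

Step 7
Reactants: 9 silylene-bridged epoxide; 10 isopropenylmagnesium bromide
Product: 11 1,3-O-(di-tert-butylsilylene)-4-isopropenyl-1-methylcyclohexane-1,3,5-triol (isopropenyl trans to O3 and O5; O5 cis to O1/O3)
Conditions: CuI (20 mol%), THF, −30 → 0 °C
Reagents that add atoms: none
Why: Copper-catalysed Grignard opening of a cyclohexene oxide under Fürst–Plattner control: in the half-chair locked by the bridge only anti attack at C4 leads to a trans-diaxial product, so isopropenyl should enter at C4 with inversion and leave O5 on the O1/O3 face, a regiochemistry that an untethered 3-alkoxy epoxide would not give.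

Step 8
Reactants: 11 silylene-bridged 4-isopropenyl-5-ol
Product: 12 1,3-O-(di-tert-butylsilylene)-1,3-dihydroxy-4-isopropenyl-1-methylcyclohexan-5-one
Conditions: Dess–Martin periodinane, NaHCO3, CH2Cl2, 0 °C → rt
Reagents that add atoms: none
Why: Dess–Martin oxidation under buffered conditions should give the β,γ-unsaturated ketone without enolisation, so C4 keeps its configuration and the alkene stays out of conjugation.

Step 9
Reactants: 13 4-methoxybenzyl alcohol; 14 trichloroethylene
Product: 16 (E)-1,2-dichlorovinyl 4-methoxybenzyl ether, via potassium 4-methoxybenzyl oxide 15 (not isolated)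
Conditions: KH, THF, 0 °C; then trichloroethylene, −50 °C → rt
Reagents that add atoms: none
Why: Vinylic substitution of trichloroethylene by alkoxide 15 (the standard entry to 1,2-dichlorovinyl ethers as ynol ether precursors) should give the E ether.

Step 10
Reactants: 12 silylene-bridged ketone; 16 (E)-1,2-dichlorovinyl 4-methoxybenzyl ether
Product: 18 5-[(4-methoxybenzyloxy)ethynyl] carbinol (alkynyl cis to isopropenyl; 5-OH cis to O1/O3; silylene kept), via lithium (4-methoxybenzyloxy)acetylide 17 (not isolated)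
Conditions: 16, n-BuLi (2.2 equiv), THF, −78 → −40 °C; then 12, −78 → −30 °C; aq. NH4Cl
Reagents that add atoms: none
Why: n-BuLi converts 16 by dehydrochlorination and Cl–Li exchange into acetylide 17, which adds to the ketone (acetylide 1,2-addition); the axial face of the carbonyl is covered by the two axial oxygens of the bridge, so attack should be equatorial, cis to isopropenyl, placing the new hydroxyl on the O1/O3 face.

Step 11
Reactants: 18 alkoxyethynyl carbinol
Product: 19 5-[(Z)-2-(4-methoxybenzyloxy)vinyl] carbinol (silylene kept)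
Conditions: H2 (1 atm), Lindlar catalyst, quinoline, EtOAc, 0 °C
Reagents that add atoms: none
Why: Lindlar semihydrogenation (syn addition of H2) should stop at the Z enol ether and leave the isopropenyl group and the benzylic ether intact.

Step 12
Reactants: 19 silylene-bridged Z-alkoxyvinyl carbinol
Product: 20 4-isopropenyl-5-[(Z)-2-(4-methoxybenzyloxy)vinyl]-1-methylcyclohexane-1,3,5-triol
Conditions: TBAF, THF, 0 °C → rt
Reagents that add atoms: none
Why: Fluoride cleavage of the silylene (desilylation) is basic and so suits the acid-labile alkoxyvinyl carbinol; once the bridge is gone the ring can turn into the chair with all three oxygens equatorial.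

Step 13
Reactants: 20 triol
Product: 21 1,3-bis-O-triethylsilyl ether of 20 (tertiary 5-OH free)
Conditions: TESCl (2.5 equiv), imidazole, DMAP (cat.), DMF, 0 → 35 °C
Reagents that add atoms: chlorotriethylsilane CC[Si](Cl)(CC)CC
Why: Chemoselective silylation with TESCl/imidazole should take the secondary O3 and the unhindered methyl carbinol O1 and leave the tertiary O5–H, which is flanked by the isopropenyl-bearing carbon and the Z-alkoxyvinyl group.

Step 14
Reactants: 21 bis-triethylsilyl cis-dialkenyl cyclohexanol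
Product: 24 (3Z)-6-(4-methoxybenzyloxy)-4,10-dimethyl-2,10-bis(triethylsilyloxy)-8-(trimethylsilyloxy)cyclodeca-3,7-diene (2R,6R,10S), via potassium alkoxide 22 (not isolated), via potassium enolate 23 (not isolated)
Conditions: KH, 18-crown-6, THF, 0 °C → rt; then TMSCl, Et3N, −78 °C
Reagents that add atoms: chlorotrimethylsilane C[Si](C)(C)Cl
Why: KH gives potassium alkoxide 22, whose 1,5-diene C6=C7–C8–C3–C4=C5 undergoes a concerted suprafacial [3,3] shift through a chair (anionic oxy-Cope rearrangement): C5–C6 forms, the ring bond C3–C8 breaks and enolate 23 results, which is O-silylated in the cold before it can expel the C6 ether or equilibrate. The closest known reaction is the alkoxide-accelerated ring expansion of 1,2-dialkenylcyclohexanols to cyclodec-5-enones. The ten-membered ring is not closed end to end: it arises by four-atom ring expansion of the cyclohexane, the new C5–C6 bond replacing C3–C8. The new C6 stereocentre (R) is controlled by the Z enol ether, which puts the PMB-oxy group axial on the chair, and by the existing C8/C3 configuration, which lets C5 reach only one face of C6. The step needs Z geometry at C3=C4 and a single C6 epimer; the two equatorial triethylsilyloxy groups hold the cyclohexane in the chair with the C8 alkenyl arm axial and isopropenyl equatorial, so that C2 sits axial on the developing C3=C4 bond, and the regiodefined C7 enolate is kept as its silyl enol ether for step 17.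

Step 15
Reactants: 25 methyl 2-(hydroxymethyl)acrylate
Product: 26 methyl 2-[(tert-butyldiphenylsilyloxy)methyl]acrylate
Conditions: TBDPSCl, imidazole, CH2Cl2, rt
Reagents that add atoms: tert-butyl(chloro)diphenylsilane CC(C)(C)[Si](Cl)(c1ccccc1)c1ccccc1
Why: Silyl ether formation at a primary alcohol (TBDPS protection) should be straightforward.

Step 16
Reactants: 26 methyl 2-[(tert-butyldiphenylsilyloxy)methyl]acrylate
Product: 27 methyl 3-(tert-butyldiphenylsilyloxy)-2-oxopropanoate
Conditions: O3, CH2Cl2, −78 °C; then Me2S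
Reagents that add atoms: ozone [O-][O+]=O
Why: Ozonolysis with reductive work-up should cleave the 1,1-disubstituted alkene to the α-keto ester and formaldehyde.

Step 17
Reactants: 24 trimethylsilyl enol ether; 27 methyl 3-(tert-butyldiphenylsilyloxy)-2-oxopropanoate
Product: 29 aldol adduct (C8 ketone; C7 bears C11(OH)(CH2OTBDPS)CO2Me; C7/C11 epimers), via lithium enolate 28 (not isolated)
Conditions: MeLi, THF, −20 → 0 °C; then 27, −78 °C; AcOH quench at −78 °C
Reagents that add atoms: none
Why: Methyllithium should cleave the Si–O bond of the enol ether to the regiodefined lithium enolate 28 (regiospecific enolate generation from a silyl enol ether), which adds through C7 to the highly electrophilic keto group of 27 (aldol addition); both new stereocentres disappear in steps 18–20.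

Step 18
Reactants: 29 aldol adduct
Product: 31 C7=C11 ene-keto ester (E/Z mixture), via C11 mesylate 30 (not isolated)
Conditions: MsCl, Et3N, CH2Cl2, −20 °C → rt
Reagents that add atoms: none
Why: Mesylation of the tertiary aldol hydroxyl followed by E1cB elimination through the C8 enol (aldol dehydration) should place the alkene at C7=C11, since mesylate leaves far more readily than the C6 ether oxygen; the C6 stereocentre is not involved.

Step 19
Reactants: 31 ene-keto ester
Product: 33 8-hydroxy butenolide (cyclic pseudo-acid; C8 epimers), via Z-keto acid 32 (not isolated)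
Conditions: Me3SnOH, ClCH2CH2Cl, 70 °C; aq. KF, then pH 4 buffer
Reagents that add atoms: trimethyltin hydroxide C[Sn](C)(C)O
Why: Trimethyltin hydroxide should cleave the methyl ester under near-neutral conditions (tin-mediated ester hydrolysis) and the Z acid 32 should close to the cyclic pseudo-acid by ring–chain tautomerism, the E ester being fed in by reversible conjugate addition at the ene-dicarbonyl unit.

Step 20
Reactants: 33 8-hydroxy butenolide
Product: 35 8,9-ylidene butenolide (6-OPMB; 2,10-bis-OTES; 13-OTBDPS), via 8-acetoxy butenolide 34 (not isolated)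
Conditions: Ac2O, Et3N, DMAP (cat.), CH2Cl2, 0 °C → rt
Reagents that add atoms: none
Why: Acetylation of the lactol and base-induced loss of acetic acid toward C9 (dehydration of a γ-hydroxybutenolide to a γ-ylidenebutenolide) should give the dienolide with the ring-cis 8E enol ether, C9 being the only carbon that can lose a proton.

Step 21
Reactants: 35 8,9-ylidene butenolide
Product: 36 C6 alcohol
Conditions: DDQ, CH2Cl2/pH 7 buffer, 0 °C
Reagents that add atoms: none
Why: Oxidative cleavage of the 4-methoxybenzyl ether with DDQ (PMB deprotection) should free the C6 hydroxyl without touching the silyl ethers or the dienolide.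

Step 22
Reactants: 36 C6 alcohol
Product: 37 C6 methacrylate
Conditions: methacrylic anhydride, Et3N, DMAP, CH2Cl2, 0 °C → rt
Reagents that add atoms: methacrylic anhydride C=C(C)C(=O)OC(=O)C(C)=C
Why: DMAP-catalysed acylation with methacrylic anhydride (esterification) should give the C6 ester with retention, all other hydroxyls still being silylated.

Step 23
Reactants: 37 C6 methacrylate
Product: 38 2,10-diol (13-OTBDPS kept)
Conditions: HF·pyridine, pyridine, THF, 0 °C
Reagents that add atoms: none
Why: Buffered HF·pyridine should remove the two triethylsilyl ethers (acidic fluoride desilylation) while the primary tert-butyldiphenylsilyl ether, far more stable to acid, survives.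

Step 24
Reactants: 38 2,10-diol
Product: 39 C2 acetate
Conditions: Ac2O, pyridine, DMAP (cat.), CH2Cl2, 0 °C
Reagents that add atoms: acetic anhydride CC(=O)OC(C)=O
Why: Acetylation with Ac2O/pyridine should take only the secondary allylic C2 hydroxyl, the tertiary C10 hydroxyl being unreactive under these conditions (chemoselective acylation).

Step 25
Reactants: 39 C2 acetate
Product: 40 CNP0122447.1
Conditions: TBAF, AcOH (1:1), THF, 0 °C → rt
Reagents that add atoms: none
Why: Acetic acid-buffered TBAF (fluoride desilylation) should free the C13 hydroxyl at near-neutral pH, which avoids acyl migration and ionisation of the tertiary allylic alcohol, and gives the target.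

**Compound list**
1 | (−)-quinic acid | O[C@@]1(C(=O)O)C[C@@H](O)[C@@H](O)[C@H](O)C1 | starting material
2 | 3,4-O-isopropylidenequinic acid 1,5-lactone | O[C@@]1(C(=O)O2)C[C@H]3OC(C)(C)O[C@H]3[C@H]2C1 | intermediate
3 | 1-(hydroxymethyl)-3,4-O-isopropylidenecyclohexane-1,3,4,5-tetrol | O[C@@]1(CO)C[C@H]2OC(C)(C)O[C@H]2[C@H](O)C1 | intermediate
4 | bis-mesylate of 3 (CH2OMs and 5-OMs, 1-OH free) | O[C@@]1(COS(C)(=O)=O)C[C@H]2OC(C)(C)O[C@H]2[C@H](OS(C)(=O)=O)C1 | intermediate
5 | spiro-epoxide (oxirane from O1 and the former carboxyl carbon; 5-OMs) | C1O[C@]12C[C@H]3OC(C)(C)O[C@H]3[C@H](OS(C)(=O)=O)C2 | intermediate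
6 | 1-methyl-3,4-O-isopropylidene-5-O-mesylcyclohexane-1,3,4,5-tetrol | O[C@@]1(C)C[C@H]2OC(C)(C)O[C@H]2[C@H](OS(C)(=O)=O)C1 | intermediate
7 | 1-methyl-5-O-mesylcyclohexane-1,3,4,5-tetrol | O[C@@]1(C)C[C@@H](O)[C@@H](O)[C@H](OS(C)(=O)=O)C1 | intermediate
8 | 4,5-epoxy-1-methylcyclohexane-1,3-diol (oxirane cis to both OH) | O[C@@]1(C)C[C@@H](O)[C@H]2O[C@H]2C1 | intermediate
9 | 1,3-O-(di-tert-butylsilylene) derivative of 8 | C[C@@]12C[C@@H](O[Si](O1)(C(C)(C)C)C(C)(C)C)[C@H]3O[C@H]3C2 | intermediate
10 | isopropenylmagnesium bromide | C=C(C)[Mg]Br | starting material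
11 | 1,3-O-(di-tert-butylsilylene)-4-isopropenyl-1-methylcyclohexane-1,3,5-triol | C[C@@]12C[C@@H](O[Si](O1)(C(C)(C)C)C(C)(C)C)[C@H](C(C)=C)[C@@H](O)C2 | intermediate
12 | silylene-bridged 4-isopropenyl-1-methyl-5-ketone | C[C@@]12C[C@@H](O[Si](O1)(C(C)(C)C)C(C)(C)C)[C@H](C(C)=C)C(=O)C2 | intermediate
13 | 4-methoxybenzyl alcohol | COc1ccc(CO)cc1 | starting material
14 | trichloroethylene | ClC=C(Cl)Cl | starting material
15 | potassium 4-methoxybenzyl oxide | COc1ccc(C[O-])cc1.[K+] | intermediate
16 | (E)-1,2-dichlorovinyl 4-methoxybenzyl ether | COc1ccc(CO/C(Cl)=C\Cl)cc1 | intermediate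
17 | lithium (4-methoxybenzyloxy)acetylide | [Li]C#COCc1ccc(OC)cc1 | intermediate
18 | silylene-bridged 5-[(4-methoxybenzyloxy)ethynyl] carbinol | C[C@@]12C[C@@H](O[Si](O1)(C(C)(C)C)C(C)(C)C)[C@H](C(C)=C)[C@](O)(C#COCc3ccc(OC)cc3)C2 | intermediate
19 | silylene-bridged 5-[(Z)-2-(4-methoxybenzyloxy)vinyl] carbinol | C[C@@]12C[C@@H](O[Si](O1)(C(C)(C)C)C(C)(C)C)[C@H](C(C)=C)[C@](O)(/C=C\OCc3ccc(OC)cc3)C2 | intermediate
20 | 4-isopropenyl-5-[(Z)-2-(4-methoxybenzyloxy)vinyl]-1-methylcyclohexane-1,3,5-triol | O[C@@]1(C)C[C@@H](O)[C@H](C(C)=C)[C@](O)(/C=C\OCc2ccc(OC)cc2)C1 | intermediate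
21 | 1,3-bis-O-triethylsilyl ether of 20 (oxy-Cope precursor) | CC[Si](CC)(CC)O[C@@]1(C)C[C@@H](O[Si](CC)(CC)CC)[C@H](C(C)=C)[C@](O)(/C=C\OCc2ccc(OC)cc2)C1 | intermediate
22 | potassium alkoxide of 21 | CC[Si](CC)(CC)O[C@@]1(C)C[C@@H](O[Si](CC)(CC)CC)[C@H](C(C)=C)[C@]([O-])(/C=C\OCc2ccc(OC)cc2)C1.[K+] | intermediate
23 | potassium enolate (C7=C8–OK) of the ten-membered ketone | C[C@@]1(O[Si](CC)(CC)CC)C/C([O-])=C/[C@H](OCc2ccc(OC)cc2)C/C(C)=C\[C@H](O[Si](CC)(CC)CC)C1.[K+] | intermediate
24 | (3Z)-6-(4-methoxybenzyloxy)-4,10-dimethyl-2,10-bis(triethylsilyloxy)-8-(trimethylsilyloxy)cyclodeca-3,7-diene (oxy-Cope product) | C[C@@]1(O[Si](CC)(CC)CC)C/C(O[Si](C)(C)C)=C/[C@H](OCc2ccc(OC)cc2)C/C(C)=C\[C@H](O[Si](CC)(CC)CC)C1 | intermediate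
25 | methyl 2-(hydroxymethyl)acrylate | C=C(CO)C(=O)OC | starting material
26 | methyl 2-[(tert-butyldiphenylsilyloxy)methyl]acrylate | C=C(CO[Si](c1ccccc1)(c1ccccc1)C(C)(C)C)C(=O)OC | intermediate
27 | methyl 3-(tert-butyldiphenylsilyloxy)-2-oxopropanoate | COC(=O)C(=O)CO[Si](c1ccccc1)(c1ccccc1)C(C)(C)C | intermediate
28 | lithium enolate (C7=C8–OLi) | C[C@@]1(O[Si](CC)(CC)CC)C/C([O-])=C/[C@H](OCc2ccc(OC)cc2)C/C(C)=C\[C@H](O[Si](CC)(CC)CC)C1.[Li+] | intermediate
29 | aldol adduct (C7/C11 epimers) | C[C@@]1(O[Si](CC)(CC)CC)CC(=O)C(C(O)(CO[Si](c2ccccc2)(c2ccccc2)C(C)(C)C)C(=O)OC)[C@H](OCc2ccc(OC)cc2)C/C(C)=C\[C@H](O[Si](CC)(CC)CC)C1 | intermediate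
30 | C11 mesylate of 29 | C[C@@]1(O[Si](CC)(CC)CC)CC(=O)C(C(OS(C)(=O)=O)(CO[Si](c2ccccc2)(c2ccccc2)C(C)(C)C)C(=O)OC)[C@H](OCc2ccc(OC)cc2)C/C(C)=C\[C@H](O[Si](CC)(CC)CC)C1 | intermediate
31 | C7=C11 ene-keto ester (E/Z mixture) | C[C@@]1(O[Si](CC)(CC)CC)CC(=O)C(=C(CO[Si](c2ccccc2)(c2ccccc2)C(C)(C)C)C(=O)OC)[C@H](OCc2ccc(OC)cc2)C/C(C)=C\[C@H](O[Si](CC)(CC)CC)C1 | intermediate
32 | (Z)-keto acid (C12 cis to C8) | C[C@@]1(O[Si](CC)(CC)CC)CC(=O)/C(=C(/CO[Si](c2ccccc2)(c2ccccc2)C(C)(C)C)C(=O)O)[C@H](OCc2ccc(OC)cc2)C/C(C)=C\[C@H](O[Si](CC)(CC)CC)C1 | intermediate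
33 | 8-hydroxy butenolide (C8 epimers) | C[C@@]1(O[Si](CC)(CC)CC)CC2(O)OC(=O)C(CO[Si](c3ccccc3)(c3ccccc3)C(C)(C)C)=C2[C@H](OCc2ccc(OC)cc2)C/C(C)=C\[C@H](O[Si](CC)(CC)CC)C1 | intermediate
34 | 8-acetoxy butenolide | C[C@@]1(O[Si](CC)(CC)CC)CC2(OC(C)=O)OC(=O)C(CO[Si](c3ccccc3)(c3ccccc3)C(C)(C)C)=C2[C@H](OCc2ccc(OC)cc2)C/C(C)=C\[C@H](O[Si](CC)(CC)CC)C1 | intermediate
35 | 8,9-ylidene butenolide (6-OPMB, 2,10-bis-OTES, 13-OTBDPS) | COc1ccc(CO[C@@H]2C/C(C)=C\[C@H](O[Si](CC)(CC)CC)C[C@](C)(O[Si](CC)(CC)CC)/C=C3/OC(=O)C(CO[Si](c4ccccc4)(c4ccccc4)C(C)(C)C)=C32)cc1 | intermediate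
36 | C6 alcohol | O[C@@H]1C/C(C)=C\[C@H](O[Si](CC)(CC)CC)C[C@](C)(O[Si](CC)(CC)CC)/C=C2/OC(=O)C(CO[Si](c3ccccc3)(c3ccccc3)C(C)(C)C)=C21 | intermediate
37 | C6 methacrylate | C=C(C)C(=O)O[C@@H]1C/C(C)=C\[C@H](O[Si](CC)(CC)CC)C[C@](C)(O[Si](CC)(CC)CC)/C=C2/OC(=O)C(CO[Si](c3ccccc3)(c3ccccc3)C(C)(C)C)=C21 | intermediate
38 | 2,10-diol (C6 methacrylate, 13-OTBDPS) | C=C(C)C(=O)O[C@@H]1C/C(C)=C\[C@H](O)C[C@](C)(O)/C=C2/OC(=O)C(CO[Si](c3ccccc3)(c3ccccc3)C(C)(C)C)=C21 | intermediate
39 | C2 acetate (13-OTBDPS) | C=C(C)C(=O)O[C@@H]1C/C(C)=C\[C@H](OC(C)=O)C[C@](C)(O)/C=C2/OC(=O)C(CO[Si](c3ccccc3)(c3ccccc3)C(C)(C)C)=C21 | intermediate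
40 | CNP0122447.1 | C=C(C)C(=O)O[C@@H]1C/C(C)=C\[C@H](OC(C)=O)C[C@](C)(O)/C=C2/OC(=O)C(CO)=C21 | target

Total step count: 25. Longest linear sequence: 22 (steps 1–8, 10–14, 17–25).

**Steps most likely to fail**

Step 14. The β-alkoxy enolate 23 may expel 4-methoxybenzyl oxide (E1cB) before it is trapped, or part of the material may rearrange through a boat or through the conformer with axial silyloxy groups, which would erode the C3=C4 geometry and the C6 configuration. The fallback sets out from 21. The tertiary hydroxyl is silylated with N-(trimethylsilyl)imidazole to the trimethylsilyl ether F1, and F1 is heated (toluene, sealed tube, about 180–200 °C, a trace of BSA as acid scavenger). The neutral siloxy-Cope rearrangement passes through the same chair and gives the silyl enol ether directly, with no free enolate, so the route is rejoined at 24.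

Step 13. The silylating agent may fail to discriminate between the two tertiary hydroxyls, so that O5 is silylated as well or O1 stays free. The fallback sets out from 20. Only the secondary hydroxyl is silylated (TESCl 1.05 equiv, imidazole, −20 °C) to the mono-triethylsilyl ether F2. F2 is rearranged as its dipotassium salt (excess KH and 18-crown-6, THF), the remote second alkoxide being a spectator, and the enolate-alkoxide is quenched with excess TESCl to the tris(triethylsilyl) compound F3. F3 then undergoes a Mukaiyama aldol addition with 27 (BF3·OEt2, CH2Cl2, −78 °C), and the route is rejoined at 29.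

Step 19. The E-configured part of 31 may fail to isomerise, so that only a fraction lactonises, or the ene-dicarbonyl unit may be consumed by conjugate addition. The fallback sets out from 29. The ester is cleaved before any dehydration (Me3SnOH, 1,2-dichloroethane, 60 °C), and the saturated γ-keto acid closes to the bicyclic lactol F4, in which the lactone ring already holds C12 cis to C8. Both molecules of water are then removed inside the ring (MsCl, Et3N, CH2Cl2, 0 °C → rt), the C8 mesylate ionising toward C9 and the C11 mesylate eliminating toward C7, and the route is rejoined at 35.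

Further compounds
F1 | step 14 | 5-O-trimethylsilyl ether of 21 | CC[Si](CC)(CC)O[C@@]1(C)C[C@@H](O[Si](CC)(CC)CC)[C@H](C(C)=C)[C@](O[Si](C)(C)C)(/C=C\OCc2ccc(OC)cc2)C1
F2 | step 13 | 3-O-triethylsilyl ether of 20 (1-OH and 5-OH free) | O[C@@]1(C)C[C@@H](O[Si](CC)(CC)CC)[C@H](C(C)=C)[C@](O)(/C=C\OCc2ccc(OC)cc2)C1
F3 | step 13 | triethylsilyl enol ether analogue of 24 (2,8,10-tris-OTES) | C[C@@]1(O[Si](CC)(CC)CC)C/C(O[Si](CC)(CC)CC)=C/[C@H](OCc2ccc(OC)cc2)C/C(C)=C\[C@H](O[Si](CC)(CC)CC)C1
F4 | step 19 | bicyclic 8,11-dihydroxy lactone (lactol of the saturated keto acid) | C[C@@]1(O[Si](CC)(CC)CC)CC2(O)OC(=O)C(O)(CO[Si](c3ccccc3)(c3ccccc3)C(C)(C)C)C2[C@H](OCc2ccc(OC)cc2)C/C(C)=C\[C@H](O[Si](CC)(CC)CC)C1
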